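Ring C (C8, C9, C11–C14) is disconnected at C9–C8 and C12–C13 in a [3+3] sense. It exploits the fact that C9 and C12 flank C11 while C8 and C13 flank C14: a temporary C11 ketone makes C9 and C12 nucleophilic, and an alkylidene β-ketophosphonate puts the β-carbon C8 and the acetyl carbon C13 on C14. The precursor is a monocyclic ring A lactone with an acetonyl arm on C10 and this acceptor arm on C5. One acid-mediated Michael addition/aldol condensation closes rings B and C and sets C8 and C9. The phosphonate then introduces the aryl-bearing C15, a Wharton transposition moves oxygen from C11 to C13, and arene oxidation triggers spirocyclisation.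

Key step: step 11

Numbering used for all compounds (that of the target): ring A = C1–C5, C10; ring B = C5–C10; ring C = C8, C9, C11–C14; C15 = CH2 on C14; C16, C17, C18 = methyl groups on C13, C8, C4; C19 = lactone C=O on C4; C20 = OCH2 on C10; C1'–C6' = dione/arene ring (C1' bears C15; C3' and C6' bear oxygen). α is the face of H5, β the face of C20. The target has 4α-Me, 5α-H, 8β-Me, 9α-H, 13β-Me, 13α-O, 14α-H, with C6'=O on the β side of the spiro centre.

In step 5, the catalyst pseudoenantiomer that leads to 8 as drawn is assigned by a test reaction. E/Z isomers of 14, 15, 20–23 and C14 epimers of 16–18 are carried as mixtures.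

Step 1
Reactants: 1 dimethyl 2-bromobenzene-1,3-dicarboxylate; 2 2-(2-bromoethyl)-2-methyl-1,3-dioxolane
Product: 4 dimethyl 2-[2-(2-methyl-1,3-dioxolan-2-yl)ethyl]benzene-1,3-dicarboxylate, via alkylzinc bromide 3 (not isolated)
Conditions: 2, Zn dust, LiCl, THF, 50 °C; then 1, Pd(OAc)2 (2 mol %), SPhos (4 mol %), THF, 50 °C
Reagents that add atoms: zinc, [Zn] (retained in intermediate 3 only)
Why: Zinc insertion into the primary bromide followed by Negishi sp2–sp3 coupling should attach the masked 3-oxobutyl chain (C6–C8, C17) to the future C5; no stereocentre is formed.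

Step 2
Reactants: 4 dimethyl 2-[2-(2-methyl-1,3-dioxolan-2-yl)ethyl]benzene-1,3-dicarboxylate
Product: 5 dimethyl all-cis-2-[2-(2-methyl-1,3-dioxolan-2-yl)ethyl]cyclohexane-1,3-dicarboxylate (meso)
Conditions: H2 (60 bar), Rh/Al2O3, i-PrOH, 60 °C
Reagents that add atoms: none
Why: Heterogeneous arene hydrogenation delivers all hydrogens to one face, so the three ring substituents should end all-cis (meso), while the ketal keeps the side-chain ketone from being reduced.

Step 3
Reactants: 5 dimethyl all-cis-2-[2-(2-methyl-1,3-dioxolan-2-yl)ethyl]cyclohexane-1,3-dicarboxylate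
Product: 6 all-cis-2-[2-(2-methyl-1,3-dioxolan-2-yl)ethyl]cyclohexane-1,3-dicarboxylic acid (meso)
Conditions: LiOH, THF/H2O, 50 °C; then 1 M HCl to pH 3, 0 °C
Reagents that add atoms: lithium hydroxide, [Li+].[OH-]
Why: Ester saponification should be faster than α-epimerisation, and brief cold acidification should leave the ketal intact.

Step 4
Reactants: 6 all-cis-2-[2-(2-methyl-1,3-dioxolan-2-yl)ethyl]cyclohexane-1,3-dicarboxylic acid
Product: 7 meso-9-[2-(2-methyl-1,3-dioxolan-2-yl)ethyl]-3-oxabicyclo[3.3.1]nonane-2,4-dione (side chain cis to both acyl carbons)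
Conditions: DCC, CH2Cl2, rt
Reagents that add atoms: none
Why: Carbodiimide dehydration of the cis-1,3-diacid should give the six-membered (glutaric-type) meso anhydride, which only the cis-diacid can form.

Step 5
Reactants: 7 meso-9-[2-(2-methyl-1,3-dioxolan-2-yl)ethyl]-3-oxabicyclo[3.3.1]nonane-2,4-dione
Product: 8 all-cis hemiester: CO2Me (C20) on C10, CO2H (C19) on C4, side chain on C5, all three on the β face
Conditions: MeOH (10 equiv), (DHQ)2AQN or (DHQD)2AQN (10 mol %, of the sense that gives hemiester 8), Et2O, –20 °C
Reagents that add atoms: methanol, CO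
Why: Cinchona-alkaloid-catalysed enantioselective methanolysis of a meso anhydride distinguishes the two enantiotopic carbonyl groups, which makes C5 a stereocentre of defined absolute configuration and differentiates C20 (ester) from C19 (acid).

Step 6
Reactants: 8 all-cis hemiester
Product: 9 10α-allyl hemiester (C10 quaternary: allyl α, CO2Me β; C4–H still present)
Conditions: LiN(i-Pr)2 (2.2 equiv), THF, –78 → –20 °C; allyl bromide, –78 °C → rt; aq. HCl work-up
Reagents that add atoms: allyl bromide, C=CCBr
Why: α-Alkylation of the ester enolate within the carboxylate/enolate dianion; allylic 1,3-strain with the exocyclic enolate should hold the C5 chain axial, so the electrophile enters anti to it and C10 is set with allyl α and C20 β.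

Step 7
Reactants: 9 10α-allyl hemiester
Product: 10 4α-methyl-10α-allyl acid ester (C4 quaternary: Me α, CO2H β; C10 as in 9)
Conditions: LiN(i-Pr)2 (2.5 equiv), THF/DMPU, –20 → 0 °C; MeI (1.05 equiv), –78 → 0 °C; aq. HCl work-up
Reagents that add atoms: iodomethane, CI
Why: C-Alkylation of the carboxylic acid enediolate (dianion) at C4, again anti to the C5 chain, should set C4 with methyl α and C19 β, cis to C20; one equivalent of MeI at low temperature avoids O-methylation.

Step 8
Reactants: 10 4α-methyl-10α-allyl acid ester
Product: 12 ring A keto lactone, 1-methyl-9-(3-oxobutyl)-5-(prop-2-en-1-yl)-3-oxabicyclo[3.3.1]nonan-2-one (4α-Me, 5α-H, 10α-allyl, 19,20-lactone bridge β), via hydroxy acid 11 (not isolated)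
Conditions: LiBH4, MeOH, THF, 60 °C; then 2 M HCl, THF, 40 °C
Reagents that add atoms: water, O
Why: Chemoselective hydride reduction of the ester beside the inert lithium carboxylate, then acid-catalysed lactonisation of the cis-1,3-diaxial hydroxy acid and ketal hydrolysis; no stereocentre is touched.

Step 9
Reactants: 12 ring A keto lactone; 13 diethyl (2-oxopropyl)phosphonate
Product: 14 ring A lactone with 10α-allyl and, on C5, a 4-(diethoxyphosphoryl)-3-methyl-5-oxohex-3-en-1-yl chain (E/Z mixture)
Conditions: TiCl4, pyridine, THF, 0 °C → rt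
Reagents that add atoms: none
Why: Knoevenagel condensation of the methyl ketone with the active methylene compound under TiCl4/pyridine activation should build the C8=C14 acceptor carrying C13 (acetyl) and the phosphonate; the alkene geometry is irrelevant because C8 becomes tetrahedral.

Step 10
Reactants: 14 allyl-substituted alkylidene β-ketophosphonate
Product: 15 key precursor: as 14 but with 10α-(2-oxopropyl) (C9–C11(=O)–C12) in place of allyl
Conditions: PdCl2 (10 mol %), CuCl, O2 (1 atm), DMF/H2O (7:1), rt
Reagents that add atoms: water, O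
Why: Wacker oxidation (Markovnikov hydroxypalladation of the terminal alkene) should give the C11 methyl ketone, the tetrasubstituted electron-poor alkene being inert.

Step 11
Reactants: 15 key precursor
Product: 18 tricyclic enone phosphonate (rings A, B, C; 11-oxo-12-ene, 13-methyl, 14-diethoxyphosphoryl as C14 epimers, 8β-Me, 9α-H, 19,20-lactone), via Michael adduct 16 (not isolated), via aldol adduct 17 (not isolated)
Conditions: TsOH·H2O (0.5 equiv), toluene, 110 °C, Dean–Stark
Reagents that add atoms: none
Why: Under acid the C11 ketone enolises toward C9 (the more substituted enol) and the O-protonated alkylidene β-ketophosphonate is a tertiary carbocation equivalent at C8, so C9 adds to C8 (intramolecular Michael addition); the C11=C12 enol then attacks the C13 acetyl group and the aldol dehydrates to the enone, the closest known reaction types being the acid-catalysed Robinson annulation and cyclohexenone formation from alkylidene 1,3-dicarbonyl compounds, here in the [3+3] sense. Ring B closes in a 6-(enolexo)-exo-trig mode and ring C in a 6-(enolendo)-exo-trig aldol mode. C8 and C9 are set in a chair-like, reversible ring B closure in which the ring A bonds C5–C6 and C10–C9 are equatorial and both the acetyl group on C9 and the bulky C14 terminus on C8 stay equatorial, so that the C8 methyl becomes axial (β, syn to C20) and H9 axial (α); C9 stays correctable by enolisation, and the other C8 epimer would put the C14 terminus 1,3-diaxial to the C20 bridge. Site selectivity in the Michael step (C9, not C12) follows from ring size (six- against eight-membered). The aldol direction (C12 onto C13, not C16 onto C11) follows from the neopentylic hindrance of the C11 carbonyl and the strain of a vinylic methyl next to C1 in the alternative enone. C14 is left as an epimer mixture because it becomes trigonal in the next step.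

Step 12
Reactants: 18 tricyclic enone phosphonate; 19 2,5-dimethoxybenzaldehyde
Product: 20 dienone: 11-oxo-12-ene with a 14-(2,5-dimethoxybenzylidene) group (C14=C15, E/Z)
Conditions: NaH, THF, 0 °C; then 19, 0 → 65 °C
Reagents that add atoms: none
Why: Vinylogous Horner–Wadsworth–Emmons olefination: the phosphonate-stabilised dienolate reacts at C14 and phosphate is expelled, which installs C15 with the aryl ring and removes the activating group; C14 is trigonal, so its earlier configuration does not matter.

Step 13
Reactants: 20 dienone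
Product: 21 12α,13α-epoxy-11-ketone (C14=C15 arylidene retained)
Conditions: t-BuOOH, DBU, CH2Cl2, 0 °C → rt
Reagents that add atoms: tert-butyl hydroperoxide, CC(C)(C)OO
Why: Weitz–Scheffer epoxidation of the α,β-bond (conjugate addition of the peroxide at C13, as with cinnamylidene ketones) from the α face, anti to the axial C8 methyl, should place oxygen α and C16 β at C13.

Step 14
Reactants: 21 12α,13α-epoxy-11-ketone
Product: 23 11-en-13α-ol (13β-Me; C14=C15 arylidene), via epoxy hydrazone 22 (not isolated)
Conditions: N2H4·H2O, AcOH (cat.), MeOH, 0 °C → rt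
Reagents that add atoms: none
Why: Wharton transposition: the hydrazone opens the epoxide and loses N2, which removes the C11 oxygen and leaves the C13–O bond untouched with its α configuration.

Step 15
Reactants: 23 11-en-13α-ol
Product: 24 saturated 13α-alcohol with 14β-(2,5-dimethoxybenzyl) and 14α-H
Conditions: H2 (1 atm), [Ir(cod)(PCy3)(py)]PF6 (5 mol %), CH2Cl2, rt
Reagents that add atoms: none
Why: Hydroxyl-directed homogeneous hydrogenation of both C=C bonds without allylic C–O hydrogenolysis; hydrogen should reach C14 from the α face (side of the C13 hydroxyl, the β face being screened by the axial C16 and C17 methyl groups), giving 14α-H with C15 β.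

Step 16
Reactants: 24 saturated 13α-alcohol
Product: 26 target spiro ether, via quinone 25 (not isolated)
Conditions: (NH4)2Ce(NO3)6, MeCN/H2O, 0 °C; then CSA (cat.), CH2Cl2, rt
Reagents that add atoms: water, O
Why: Oxidative demethylation gives the 2-alkyl-1,4-benzoquinone, and intramolecular oxa-Michael addition (5-exo-trig) of the C13 hydroxyl to the substituted carbon C1' closes the tetrahydrofuran; the spiro centre should be set under thermodynamic control of the reversible addition, with the planar C6'=O on the β side next to C16.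

Compound list
1 | dimethyl 2-bromobenzene-1,3-dicarboxylate | COC(=O)c1cccc(C(=O)OC)c1Br | starting material
2 | 2-(2-bromoethyl)-2-methyl-1,3-dioxolane | CC1(CCBr)OCCO1 | starting material
3 | [2-(2-methyl-1,3-dioxolan-2-yl)ethyl]zinc bromide | CC1(CC[Zn]Br)OCCO1 | intermediate (not isolated)
4 | dimethyl 2-[2-(2-methyl-1,3-dioxolan-2-yl)ethyl]benzene-1,3-dicarboxylate | COC(=O)c1cccc(C(=O)OC)c1CCC1(C)OCCO1 | intermediate
5 | dimethyl all-cis-2-[2-(2-methyl-1,3-dioxolan-2-yl)ethyl]cyclohexane-1,3-dicarboxylate (meso) | CC1(OCCO1)CC[C@@H]2[C@H](C(=O)OC)CCC[C@@H]2C(=O)OC | intermediate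
6 | all-cis-2-[2-(2-methyl-1,3-dioxolan-2-yl)ethyl]cyclohexane-1,3-dicarboxylic acid (meso) | CC1(OCCO1)CC[C@@H]2[C@H](C(=O)O)CCC[C@@H]2C(=O)O | intermediate
7 | meso-9-[2-(2-methyl-1,3-dioxolan-2-yl)ethyl]-3-oxabicyclo[3.3.1]nonane-2,4-dione | CC1(OCCO1)CC[C@@H]2[C@H]3CCC[C@@H]2C(=O)OC3=O | intermediate
8 | all-cis hemiester, CO2Me (C20) on C10 and CO2H (C19) on C4 | CC1(OCCO1)CC[C@@H]2[C@H](C(=O)OC)CCC[C@@H]2C(=O)O | intermediate
9 | 10α-allyl hemiester (allyl trans to the C5 chain) | CC1(OCCO1)CC[C@@H]2[C@@](C(=O)OC)(CC=C)CCC[C@@H]2C(=O)O | intermediate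
10 | 4α-methyl-10α-allyl acid ester | CC1(OCCO1)CC[C@@H]2[C@@](C(=O)OC)(CC=C)CCC[C@]2(C)C(=O)O | intermediate
11 | hydroxy acid (C20 = CH2OH, C19 = CO2H, ketal intact) | CC1(OCCO1)CC[C@@H]2[C@@](CO)(CC=C)CCC[C@]2(C)C(=O)O | intermediate (not isolated)
12 | ring A keto lactone, 1-methyl-9-(3-oxobutyl)-5-(prop-2-en-1-yl)-3-oxabicyclo[3.3.1]nonan-2-one (4α-Me, 5α-H, 10α-allyl) | CC(=O)CC[C@@H]1[C@]2(CCC[C@]1(C)C(=O)OC2)CC=C | intermediate
13 | diethyl (2-oxopropyl)phosphonate | CCOP(=O)(OCC)CC(C)=O | starting material
14 | allyl lactone with 4-(diethoxyphosphoryl)-3-methyl-5-oxohex-3-en-1-yl chain on C5 (E/Z) | CC(=O)C(=C(C)CC[C@@H]1[C@]2(CCC[C@]1(C)C(=O)OC2)CC=C)P(=O)(OCC)OCC | intermediate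
15 | key precursor, 10α-(2-oxopropyl) analogue of 14 | CC(=O)C(=C(C)CC[C@@H]1[C@]2(CCC[C@]1(C)C(=O)OC2)CC(C)=O)P(=O)(OCC)OCC | intermediate
16 | Michael adduct: trans-fused rings A/B, 8β-Me, 8α-[1-(diethoxyphosphoryl)-2-oxopropyl], 9β-acetyl, 9α-H | C[C@@]1(C(C(C)=O)P(=O)(OCC)OCC)CC[C@@H]2[C@]3(CCC[C@]2(C)C(=O)OC3)[C@H]1C(C)=O | intermediate (not isolated)
17 | aldol adduct: ring C closed, 11-oxo, 13-hydroxy-13-methyl, 14-phosphonate (C13, C14 epimers) | C[C@@]12CC[C@@H]3[C@]4(CCC[C@]3(C)C(=O)OC4)[C@H]1C(=O)CC(C)(O)C2P(=O)(OCC)OCC | intermediate (not isolated)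
18 | tricyclic enone phosphonate: 11-oxo-12-ene, 13-Me, 14-P(O)(OEt)2 (C14 epimers), 8β-Me, 9α-H | C[C@@]12CC[C@@H]3[C@]4(CCC[C@]3(C)C(=O)OC4)[C@H]1C(=O)C=C(C)C2P(=O)(OCC)OCC | intermediate
19 | 2,5-dimethoxybenzaldehyde | COc1ccc(OC)c(C=O)c1 | starting material
20 | dienone: 11-oxo-12-ene, 14-(2,5-dimethoxybenzylidene) (E/Z) | C[C@@]12CC[C@@H]3[C@]4(CCC[C@]3(C)C(=O)OC4)[C@H]1C(=O)C=C(C)C2=Cc1cc(OC)ccc1OC | intermediate
21 | 12α,13α-epoxy-11-ketone | C[C@@]12CC[C@@H]3[C@]4(CCC[C@]3(C)C(=O)OC4)[C@H]1C(=O)[C@@H]1O[C@]1(C)C2=Cc1cc(OC)ccc1OC | intermediate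
22 | hydrazone of 21 at C11 | C[C@@]12CC[C@@H]3[C@]4(CCC[C@]3(C)C(=O)OC4)[C@H]1C(=NN)[C@@H]1O[C@]1(C)C2=Cc1cc(OC)ccc1OC | intermediate (not isolated)
23 | 11-en-13α-ol (13β-Me), 14-arylidene | C[C@@]12CC[C@@H]3[C@]4(CCC[C@]3(C)C(=O)OC4)[C@H]1C=C[C@](C)(O)C2=Cc1cc(OC)ccc1OC | intermediate
24 | saturated 13α-ol with 14β-(2,5-dimethoxybenzyl), 14α-H | C[C@@]12CC[C@@H]3[C@]4(CCC[C@]3(C)C(=O)OC4)[C@H]1CC[C@](C)(O)[C@H]2Cc1cc(OC)ccc1OC | intermediate
25 | quinone alcohol: 14β-[(3,6-dioxocyclohexa-1,4-dien-1-yl)methyl], 13α-OH | C[C@@]12CC[C@@H]3[C@]4(CCC[C@]3(C)C(=O)OC4)[C@H]1CC[C@](C)(O)[C@H]2CC1=CC(=O)C=CC1=O | intermediate (not isolated)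
26 | target spiro ether CNP0290557.1 | C[C@@]12CC[C@@H]3[C@]4(CCC[C@]3(C)C(=O)OC4)[C@H]1CC[C@]1(C)O[C@]3(CC(=O)C=CC3=O)C[C@@H]21 | target

Total step count: 16. Longest linear sequence: 16 steps (1 → 26).

Steps most likely to fail

Step 11. The acid-generated enol may be too weak a nucleophile for the tetrasubstituted acceptor, which can instead deconjugate; ring B may also close with poor facial selectivity at C8, or ring C may close by the wrong aldol direction. The fallback sets out from 15 and comes back at 18. Compound 15 is condensed with pyrrolidine (TsOH cat., benzene, Dean–Stark) to the pyrrolidine enamine F1 (double-bond isomers equilibrate; the C9=C11 isomer is the reactive one). Heated in MeCN, this neutral, preformed nucleophile adds to C8 in an intramolecular Stork enamine Michael reaction. Aqueous AcOH/NaOAc is then added to the same flask to hydrolyse the iminium ion and to drive the aldol condensation of C12 onto C13, so that both bonds still arise in one operation.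

Step 14. Hydrazone formation at the C11 carbonyl may not occur, because its β face is flanked by the syn-axial C17 and C20 groups; hydrazine may then attack the lactone instead. The fallback sets out from 21 and comes back at 24. The epoxy ketone is cleaved reductively at C12–O with SmI2 (THF/MeOH, –78 °C) to the β-hydroxy ketone F3, the C13–O bond and its configuration being kept. Deprotonation with LiN(SiMe3)2 (2.2 equiv, –78 °C; alkoxide, then the kinetic C12 enolate) and O-sulfonylation with PhNTf2 give the enol triflate F4. Hydrogenation over PtO2 (H2, Et3N, EtOAc) removes the triflate by hydrogenolysis and saturates both C=C bonds, hydrogen again reaching C14 from the α face, which gives 24 without any nucleophilic attack at C11.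

Step 12. The neopentylic C14 carbanion may add only reversibly to the hindered, electron-rich aldehyde, so that no oxaphosphetane forms and no olefination takes place. The fallback sets out from 18 and comes back at 20. The anion of 18 (NaH, THF) is olefinated with paraformaldehyde, a far more reactive and unhindered carbonyl partner, to the 14-methylidene dienone F2. A Heck reaction with 2-bromo-1,4-dimethoxybenzene (Pd(OAc)2, P(o-tol)3, Et3N, DMF, 100 °C) then places the aryl group on the terminal carbon C15; β-hydride elimination is possible only from C15, so the arylidene dienone 20 results.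

Further compounds
F1 | step 11 | pyrrolidine enamine of 15 (C9=C11 isomer drawn) | CC(=O)C(=C(C)CC[C@@H]1[C@]2(CCC[C@]1(C)C(=O)OC2)C=C(C)N1CCCC1)P(=O)(OCC)OCC
F2 | step 12 | 14-methylidene dienone (11-oxo-12-ene, C14=CH2) | C[C@@]12CC[C@@H]3[C@]4(CCC[C@]3(C)C(=O)OC4)[C@H]1C(=O)C=C(C)C2=C
F3 | step 14 | 13α-hydroxy-11-ketone (13β-Me, 14-arylidene) | C[C@@]12CC[C@@H]3[C@]4(CCC[C@]3(C)C(=O)OC4)[C@H]1C(=O)C[C@](C)(O)C2=Cc1cc(OC)ccc1OC
F4 | step 14 | 11-en-11-yl triflate of F3 (13α-OH free) | C[C@@]12CC[C@@H]3[C@]4(CCC[C@]3(C)C(=O)OC4)[C@H]1C(OS(=O)(=O)C(F)(F)F)=C[C@](C)(O)C2=Cc1cc(OC)ccc1OC
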